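Remark on the chemistry: ring A is the prenylated arene, ring B the oxepine, ring C the resorcinol-derived arene and ring D the dihydropyran; C10 and C11 are the olefinic carbons of ring B (C10 bears ring C and the ring D oxygen, C11 bears ring A), and ring D is numbered O1, C2 (quaternary), C3 (carbinol), C4, C5 (= C11), C6 (= C10).

## Analysis of the target

The target is a tetracycle in which a dibenzo[b,f]oxepine (rings A, B, C) shares its C10=C11 olefin with a 3,4-dihydro-2H-pyran (ring D). That olefin is therefore a tetrasubstituted enol ether: C10 carries ring C and the ring D oxygen, C11 carries ring A and the ring D methylene. Ring A is pentasubstituted (C11, the ether oxygen, a free hydroxyl, and a prenyl group ortho to that hydroxyl). Ring C is a resorcinol unit whose oxygen ortho to C10 is the ether bridge and whose oxygen para to C10 is a free phenol. Ring D holds the only two stereocentres, and they are adjacent: the oxygen-bearing quaternary C2 (methyl and 4-methylpent-3-enyl) and the secondary carbinol C3. Both are S, which puts the hydroxyl trans to the methyl group and cis to the homoprenyl chain. The electron-rich enol ether, the two trisubstituted olefins and the ortho-prenylphenol rule out acid at the end of the synthesis, and the olefins rule out hydrogenolysis. The hard points are the seven-membered ring flanked by a tetrasubstituted olefin with two ortho-substituted arenes, the substitution pattern of ring A, and the oxygenated quaternary centre next to a carbinol. The strategy rests on one feature: the ether oxygen joins the ring C carbon ortho to C10 to the ring A carbon ortho to C11, and because C10=C11 is locked inside ring D the two arenes are necessarily cis, so the O–ring A bond of ring B can be made last.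

## Retrosynthetic reasoning

Target 24 is cut at the bond between the bridging oxygen and ring A, giving the unprotected cis-diaryl dihydropyran 23 with a phenol on ring C and a chloride on ring A. This bond is chosen because everything else in 24 is then already in place and nothing follows the closure. Cutting a C–C bond of ring B instead would mean forming the tetrasubstituted olefin late. The forward reaction is a palladium-catalysed O-arylation that has to select the one hydroxyl able to reach the chloride.

Precursor 23 is traced to its tetrasilyl ether 22, and 22 is cut at the C10–ring C bond into ketene acetal phosphate 18 and arylboronate 21. C10 is an enol-ether carbon, so it is the carbonyl carbon of a lactone in disguise. The cut places the olefin geometry inside a ring and lets ring C arrive as a simple boronate. The forward Suzuki–Miyaura coupling must insert into the C–O(P) bond and leave the ring A chloride alone, which is why that halogen is chlorine and the catalyst carries triphenylphosphine. Silyl groups are used throughout so that the last deprotection needs only fluoride.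

Phosphate 18 comes from δ-lactone 16 by enolisation. Lactone 16 is opened at the acyl–oxygen bond to the tertiary hydroxy ester 15, and the C11–C4 bond is cut to give arylacetate 12 and triflate 7 (joined in the forward sense as ester 14). The secondary oxygen must stay silylated while the tertiary one is released, otherwise the five-membered lactone would form. The stereocentre created at C11 is of no concern, since it becomes trigonal in 18.

Triflate 7 carries both stereocentres. It is traced through diol 5 and bis-silyl ether 4 to triol 3, and 3 to epoxide 2 and nerol 1. Anti opening of the Z-derived epoxide at its tertiary carbon gives exactly the trans relation between hydroxyl and methyl. The asymmetric epoxidation of the allylic alcohol sets the absolute configuration and ignores the remote olefin.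

Arylacetate 12 is traced through iodide 11 and phenol 10 to ester 9 and the purchasable acid 8. The prenyl group is put in by cross-coupling at a position fixed by a regioselective iodination, not by direct C-prenylation of the phenol, which would give mixtures.

Boronate 21 is traced through bromide 20 to 4-bromoresorcinol 19, whose bromine already marks the carbon that becomes attached to C10.

## Alternatives that were turned down

Alternative 1: Ring A itself is dismantled into three pieces by cutting three of its C–C bonds. In the forward sense, irradiation of diazo ketone A2 triggers a Wolff rearrangement. The ketene function so formed adds [2+2] to the alkyne of aryl ethynyl ether A3, and four-electron ring opening, six-electron ring closure and tautomerisation give phenol A1. In A1 the ether oxygen, the hydroxyl, the prenyl group and the acetate arm for C11 are placed by connectivity alone. On regiocontrol of ring A this plan is stronger than the chosen one, which relies on a selective iodination and on linear prenyl transfer. It also has the diaryl ether in hand before any ring is closed. Against it: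
- The key step builds a benzene ring whose pattern is reached from purchasable acid 8 in four routine steps.
- A2 holds a skipped diene next to an enone and is prone to isomerisation.
- A3 is a sensitive ynol ether that needs several steps.
- A1 still lacks ring B, ring D and both stereocentres. Ring B would have to be closed by an acid-mediated acylation onto ring C in the presence of a free ortho-prenylphenol, and ring D by alkylation at C11 with 7 followed by an acidic cyclodehydration.

The chosen route buys both arenes, uses no acid once the prenyl group and the enol ether are present, and is shorter.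

Alternative 2: Ring C is dismantled into three alkynes; one of the three new C–C bonds is also a bond of ring B. In the forward sense a cationic rhodium catalyst with a chelating bisphosphine cyclotrimerises diyne A5 with alkynylboronate A6 to give tetracycle A4, forming ring C and closing ring B at once. The plan forms two rings and three bonds in one neutral step. It makes the O–ring A bond early by simple ynol ether chemistry, and it avoids both a hindered boronate coupling and a demanding C–O reductive elimination; on these points it is stronger. Against it: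
- The tether between the alkynes of A5 has five atoms and includes the tetrasubstituted olefin, so a seven-membered ring must form within the metallacycle. This is far less favourable than the five- and six-membered cases, and self-trimerisation of A6 can compete.
- The position of boron depends only on the bulk of the silyl group.
- A5 needs an aryl ethynyl ether next to a bulky substituent and an alkynyl ketene acetal, which would itself be made from phosphate 18.
- Three operations follow the key step: oxidation of C–B in the presence of an enol ether and two olefins, removal of the aryl–silicon group (normally acid), and O-desilylation.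

The chosen route needs the same lactone chemistry, ends with the ring closure, and has no step after it.

Alternative 3: The seven-membered ring and the C11–ring A bond are traced back to a six-membered ring. In the forward sense an alkyllithium exchanges one bromine of xanthenol A8, which creates a carbenoid centre next to the alkoxide. A 1,2-aryl shift with loss of bromide expands the central ring and, after protonation, gives oxepinone A7 with the complete ring D side chain at C11. The diaryl ether is present from the start. The symmetry of A8 makes the choice of migrating arene irrelevant. The ring-forming event is a rearrangement with a strong driving force, so on robustness of the ring B construction it is at least as strong as the chosen closure. Against it: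
- A7 carries two nearly identical silyloxy arenes, and the prenyl group must afterwards go onto ring A only; nothing in A7 secures that.
- The tertiary silyl ether must then be removed selectively and ring D closed by acid-promoted cyclodehydration onto the C10 ketone, which endangers the olefins.
- The addition that makes A8 puts a hindered dibromo carbanion onto a poorly electrophilic diaryl ketone.
- At least four steps follow the key step.

The chosen route keeps rings A and C distinct from the outset, installs the prenyl group before the fragments meet, and forms the enol ether from a lactone under basic conditions.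

Key step: step 17

## Route

Step 1
Reactants: 1 nerol, (2Z)-3,7-dimethylocta-2,6-dien-1-ol
Product: 2 [(2S,3R)-3-methyl-3-(4-methylpent-3-en-1-yl)oxiran-2-yl]methanol
Conditions: Ti(OiPr)4 (10 mol%), L-(+)-diethyl tartrate (12 mol%), t-BuOOH, 4 Å MS, CH2Cl2, −20 °C
Reagents that add atoms: tert-butyl hydroperoxide, CC(C)(C)OO
Why: Katsuki–Sharpless asymmetric epoxidation; only the olefin of the titanium-bound allylic alcohol is oxidised, so the remote trisubstituted olefin is untouched. With L-(+)-tartrate the Z-allylic alcohol should give the (2S,3R)-epoxide; Z substrates are somewhat less selective than E ones, so the enantiomeric purity should be checked here and can be raised by crystallising a derivative of 3.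

Step 2
Reactants: 2 [(2S,3R)-3-methyl-3-(4-methylpent-3-en-1-yl)oxiran-2-yl]methanol
Product: 3 (2S,3S)-3,7-dimethyloct-6-ene-1,2,3-triol
Conditions: HClO4 (cat.), THF–H2O, 0 °C
Reagents that add atoms: water, O
Why: Acid-catalysed epoxide hydrolysis; water attacks the protonated epoxide at the tertiary carbon C3, which bears most of the positive charge, from the side opposite the leaving oxygen. C3 is thereby inverted from R to S while C2 keeps its S configuration, which gives the hydroxyl/methyl relation needed in ring D.

Step 3
Reactants: 3 (2S,3S)-3,7-dimethyloct-6-ene-1,2,3-triol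
Product: 4 (2S,3S)-1,2-bis(tert-butyldimethylsilyloxy)-3,7-dimethyloct-6-en-3-ol
Conditions: TBSCl (2.4 equiv), imidazole, DMAP (cat.), DMF, rt → 40 °C
Reagents that add atoms: tert-butyldimethylsilyl chloride, CC(C)(C)[Si](C)(C)Cl
Why: Imidazole-promoted silylation discriminates by steric demand: the primary and secondary hydroxyls react, the tertiary one does not under these conditions.

Step 4
Reactants: 4 (2S,3S)-1,2-bis(tert-butyldimethylsilyloxy)-3,7-dimethyloct-6-en-3-ol
Product: 5 (2S,3S)-2-(tert-butyldimethylsilyloxy)-3,7-dimethyloct-6-ene-1,3-diol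
Conditions: HF·pyridine, pyridine, THF, 0 °C
Reagents that add atoms: none
Why: Selective desilylation; buffered fluoride cleaves the unhindered primary silyl ether much faster than the secondary one, which is shielded by the adjacent quaternary carbon.

Step 5
Reactants: 5 (2S,3S)-2-(tert-butyldimethylsilyloxy)-3,7-dimethyloct-6-ene-1,3-diol
Product: 7 (2S,3S)-2-(tert-butyldimethylsilyloxy)-3,7-dimethyl-3-(trimethylsilyloxy)oct-6-en-1-yl trifluoromethanesulfonate, via hydroxy triflate 6 (not isolated)
Conditions: Tf2O, 2,6-lutidine, CH2Cl2, −78 °C; then Me3SiOTf, −78 → −40 °C; cold NaHCO3 work-up, used at once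
Reagents that add atoms: trifluoromethanesulfonic anhydride, O=S(=O)(OS(=O)(=O)C(F)(F)F)C(F)(F)F; trimethylsilyl trifluoromethanesulfonate, C[Si](C)(C)OS(=O)(=O)C(F)(F)F
Why: Sulfonylation at −78 °C is selective for the primary hydroxyl. The tertiary hydroxyl is then capped in the same flask as a labile trimethylsilyl ether, so that it can neither close an oxetane onto the triflate nor quench the enolate in step 10.

Step 6
Reactants: 8 2-chloro-4-hydroxyphenylacetic acid
Product: 9 methyl 2-(2-chloro-4-hydroxyphenyl)acetate
Conditions: MeOH, H2SO4 (cat.), reflux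
Reagents that add atoms: methanol, CO
Why: Fischer esterification; the phenol and the aryl chloride are inert.

Step 7
Reactants: 9 methyl 2-(2-chloro-4-hydroxyphenyl)acetate
Product: 10 methyl 2-(2-chloro-4-hydroxy-5-iodophenyl)acetate
Conditions: N-iodosuccinimide (1.05 equiv), TsOH·H2O (cat.), MeCN, 0 °C → rt
Reagents that add atoms: N-iodosuccinimide, O=C1CCC(=O)N1I
Why: Electrophilic aromatic iodination directed ortho by the hydroxyl, whose para position is blocked. C5 is also para to chlorine and unhindered, whereas C3 lies between chlorine and hydroxyl, so substitution should occur at C5.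

Step 8
Reactants: 10 methyl 2-(2-chloro-4-hydroxy-5-iodophenyl)acetate
Product: 11 methyl 2-[2-chloro-5-iodo-4-(triisopropylsilyloxy)phenyl]acetate
Conditions: i-Pr3SiCl, imidazole, DMF, rt
Reagents that add atoms: triisopropylsilyl chloride, CC(C)[Si](Cl)(C(C)C)C(C)C
Why: Phenol silylation; the triisopropylsilyl ether is chosen because it withstands the amide bases, the mild acid and the aqueous base of steps 9 to 15 and is removed by fluoride.

Step 9
Reactants: 11 methyl 2-[2-chloro-5-iodo-4-(triisopropylsilyloxy)phenyl]acetate
Product: 12 methyl 2-[2-chloro-5-(3-methylbut-2-en-1-yl)-4-(triisopropylsilyloxy)phenyl]acetate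
Conditions: Bu3SnCH2CH=CMe2 (1.3 equiv), Pd(PPh3)4 (5 mol%), DMF, 90 °C
Reagents that add atoms: tributyl(3-methylbut-2-en-1-yl)stannane, CCCC[Sn](CCCC)(CCCC)CC=C(C)C
Why: Stille coupling; with triphenylphosphine ligands zerovalent palladium inserts into the C–I bond and not into the C–Cl bond. The prenyl group is expected to be transferred through its primary carbon, giving the linear isomer.

Step 10
Reactants: 12 methyl 2-[2-chloro-5-(3-methylbut-2-en-1-yl)-4-(triisopropylsilyloxy)phenyl]acetate; 7 (2S,3S)-2-(tert-butyldimethylsilyloxy)-3,7-dimethyl-3-(trimethylsilyloxy)oct-6-en-1-yl trifluoromethanesulfonate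
Product: 14 methyl (4S,5S)-4-(tert-butyldimethylsilyloxy)-2-[2-chloro-5-(3-methylbut-2-en-1-yl)-4-(triisopropylsilyloxy)phenyl]-5,9-dimethyl-5-(trimethylsilyloxy)dec-8-enoate (both C2 epimers), via lithium enolate 13 (not isolated)
Conditions: LiN(SiMe3)2 (1.25 equiv), 12 (1.3 equiv), THF, −78 °C; then 7 (1.0 equiv), DMPU, −78 → −30 °C
Reagents that add atoms: none
Why: Ester enolate alkylation; the stabilised arylacetate enolate displaces the primary triflate by SN2 at carbon. The new stereocentre at C2 of the ester forms as a mixture, which is of no consequence because this carbon becomes trigonal in step 12.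

Step 11
Reactants: 14 methyl (4S,5S)-4-(tert-butyldimethylsilyloxy)-2-[2-chloro-5-(3-methylbut-2-en-1-yl)-4-(triisopropylsilyloxy)phenyl]-5,9-dimethyl-5-(trimethylsilyloxy)dec-8-enoate
Product: 16 (5S,6S)-5-(tert-butyldimethylsilyloxy)-3-[2-chloro-5-(3-methylbut-2-en-1-yl)-4-(triisopropylsilyloxy)phenyl]-6-methyl-6-(4-methylpent-3-en-1-yl)tetrahydro-2H-pyran-2-one (both C3 epimers), via hydroxy ester 15 (not isolated)
Conditions: PPTS (cat.), MeOH–CH2Cl2, rt; evaporate; then camphorsulfonic acid (cat.), toluene, 4 Å MS, 50 °C
Reagents that add atoms: none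
Why: Mild acid methanolysis removes only the tertiary trimethylsilyl ether, and acid-catalysed transesterification then closes the six-membered lactone, helped by the fully substituted carbinol carbon (Thorpe–Ingold effect). The secondary oxygen stays silylated, so the five-membered lactone cannot form, and no alkoxide is generated, so the silyl group cannot migrate to the tertiary oxygen.

Step 12
Reactants: 16 (5S,6S)-5-(tert-butyldimethylsilyloxy)-3-[2-chloro-5-(3-methylbut-2-en-1-yl)-4-(triisopropylsilyloxy)phenyl]-6-methyl-6-(4-methylpent-3-en-1-yl)tetrahydro-2H-pyran-2-one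
Product: 18 (2S,3S)-3-(tert-butyldimethylsilyloxy)-5-[2-chloro-5-(3-methylbut-2-en-1-yl)-4-(triisopropylsilyloxy)phenyl]-2-methyl-2-(4-methylpent-3-en-1-yl)-3,4-dihydro-2H-pyran-6-yl diphenyl phosphate, via potassium enolate 17 (not isolated)
Conditions: KN(SiMe3)2 (1.3 equiv), THF–DMPU, −78 °C; then (PhO)2P(O)Cl, −78 → 0 °C; chromatography on Et3N-deactivated silica
Reagents that add atoms: diphenyl chlorophosphate, O=P(Cl)(Oc1ccccc1)Oc1ccccc1
Why: Enolisation of the α-aryl lactone and O-phosphorylation give the ketene acetal phosphate. This fixes the C10=C11 olefin inside ring D and turns C10 into a cross-coupling electrophile.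

Step 13
Reactants: 19 4-bromoresorcinol (4-bromobenzene-1,3-diol)
Product: 20 1-bromo-2,4-bis(tert-butyldimethylsilyloxy)benzene
Conditions: TBSCl (2.4 equiv), imidazole, DMF, rt
Reagents that add atoms: tert-butyldimethylsilyl chloride, CC(C)(C)[Si](C)(C)Cl
Why: Phenol silylation; the smaller tert-butyldimethylsilyl group is used on ring C to keep the position ortho to the future C10 bond as uncongested as possible.

Step 14
Reactants: 20 1-bromo-2,4-bis(tert-butyldimethylsilyloxy)benzene
Product: 21 2-[2,4-bis(tert-butyldimethylsilyloxy)phenyl]-4,4,5,5-tetramethyl-1,3,2-dioxaborolane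
Conditions: B2pin2, PdCl2(dppf) (5 mol%), KOAc, 1,4-dioxane, 90 °C
Reagents that add atoms: bis(pinacolato)diboron, CC1(C)OB(OC1(C)C)B1OC(C)(C)C(C)(C)O1
Why: Miyaura borylation; the acetate base is mild enough for aryl silyl ethers, and no aryllithium is formed that could undergo oxygen-to-carbon silyl migration.

Step 15
Reactants: 18 (2S,3S)-3-(tert-butyldimethylsilyloxy)-5-[2-chloro-5-(3-methylbut-2-en-1-yl)-4-(triisopropylsilyloxy)phenyl]-2-methyl-2-(4-methylpent-3-en-1-yl)-3,4-dihydro-2H-pyran-6-yl diphenyl phosphate; 21 2-[2,4-bis(tert-butyldimethylsilyloxy)phenyl]-4,4,5,5-tetramethyl-1,3,2-dioxaborolane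
Product: 22 (2S,3S)-6-[2,4-bis(tert-butyldimethylsilyloxy)phenyl]-3-(tert-butyldimethylsilyloxy)-5-[2-chloro-5-(3-methylbut-2-en-1-yl)-4-(triisopropylsilyloxy)phenyl]-2-methyl-2-(4-methylpent-3-en-1-yl)-3,4-dihydro-2H-pyran
Conditions: 21 (1.8 equiv), Pd(PPh3)4 (10 mol%), K3PO4 (2 M aq., 3 equiv), 1,4-dioxane, 85 °C
Reagents that add atoms: none
Why: Suzuki–Miyaura coupling of a lactone-derived ketene acetal phosphate; triphenylphosphine-ligated zerovalent palladium inserts into the alkenyl C–O(P) bond but not into the electron-rich aryl chloride. Partial loss of aryl silyl groups under the aqueous base does no harm, since step 16 removes them all.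

Step 16
Reactants: 22 (2S,3S)-6-[2,4-bis(tert-butyldimethylsilyloxy)phenyl]-3-(tert-butyldimethylsilyloxy)-5-[2-chloro-5-(3-methylbut-2-en-1-yl)-4-(triisopropylsilyloxy)phenyl]-2-methyl-2-(4-methylpent-3-en-1-yl)-3,4-dihydro-2H-pyran
Product: 23 4-[(2S,3S)-5-[2-chloro-4-hydroxy-5-(3-methylbut-2-en-1-yl)phenyl]-3-hydroxy-2-methyl-2-(4-methylpent-3-en-1-yl)-3,4-dihydro-2H-pyran-6-yl]benzene-1,3-diol
Conditions: Bu4NF (6 equiv), THF, 0 → 40 °C, Ar; aq. NH4Cl work-up
Reagents that add atoms: none
Why: Fluoride-mediated desilylation of the three aryl silyl ethers and the alkyl silyl ether; the medium is basic to neutral, so the enol ether and the prenyl groups are not exposed to acid.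

Step 17
Reactants: 23 4-[(2S,3S)-5-[2-chloro-4-hydroxy-5-(3-methylbut-2-en-1-yl)phenyl]-3-hydroxy-2-methyl-2-(4-methylpent-3-en-1-yl)-3,4-dihydro-2H-pyran-6-yl]benzene-1,3-diol
Product: 24 CNP0185870.1, the (2S,3S)-configured dihydropyrano-fused dibenzo[b,f]oxepine (target)
Conditions: Pd2(dba)3 (5 mol%), 2-di-tert-butylphosphino-2',4',6'-triisopropylbiphenyl (12 mol%), K3PO4 (4 equiv), toluene–1,4-dioxane, 0.01 M, 100 °C, Ar
Reagents that add atoms: none
Why: The phosphine-ligated zerovalent palladium inserts into the ring A C–Cl bond, the phosphate base generates the phenoxides, the ring C ortho phenoxide replaces chloride on palladium to give an eight-membered aryl(aryloxo)palladium chelate, and C–O reductive elimination, which the bulky di-tert-butylbiarylphosphine promotes, forms the O–ring A bond. The closest known reaction type is the palladium-catalysed coupling of phenols with aryl chlorides to diaryl ethers (Buchwald–Hartwig-type C–O coupling), including its intramolecular use for dibenzo-fused seven-membered ethers. Ring B is closed as a seven-membered ring by intramolecular O-arylation, with the C10=C11 olefin of ring D holding the two arenes cis and the reacting atoms within reach. No stereocentre is formed, and the two existing ones are remote from the reacting atoms and carry no epimerisable hydrogen. The step needs chemoselectivity among three phenols and one alcohol: the ring A hydroxyl and the ring C para hydroxyl can only react between molecules, which high dilution suppresses, whereas the ring C ortho hydroxyl reacts within the molecule. Closure through the ring D alcohol would create a bridged ring with the olefin at a bridgehead (Bredt's rule), and that alcohol is hardly deprotonated by the phosphate base. Chlorine was chosen as the halogen because it passes through steps 9 and 15 unchanged under triphenylphosphine catalysts and is activated only by the electron-rich bulky phosphine used here.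

## Compound list

1 | nerol, (2Z)-3,7-dimethylocta-2,6-dien-1-ol | CC(C)=CCC/C(C)=C\CO | starting material
2 | [(2S,3R)-3-methyl-3-(4-methylpent-3-en-1-yl)oxiran-2-yl]methanol | CC(C)=CCC[C@@]1(C)O[C@H]1CO | intermediate
3 | (2S,3S)-3,7-dimethyloct-6-ene-1,2,3-triol | CC(C)=CCC[C@](C)(O)[C@@H](O)CO | intermediate
4 | (2S,3S)-1,2-bis(tert-butyldimethylsilyloxy)-3,7-dimethyloct-6-en-3-ol | CC(C)=CCC[C@](C)(O)[C@@H](O[Si](C)(C)C(C)(C)C)CO[Si](C)(C)C(C)(C)C | intermediate
5 | (2S,3S)-2-(tert-butyldimethylsilyloxy)-3,7-dimethyloct-6-ene-1,3-diol | CC(C)=CCC[C@](C)(O)[C@@H](O[Si](C)(C)C(C)(C)C)CO | intermediate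
6 | (2S,3S)-2-(tert-butyldimethylsilyloxy)-3-hydroxy-3,7-dimethyloct-6-en-1-yl trifluoromethanesulfonate | CC(C)=CCC[C@](C)(O)[C@@H](O[Si](C)(C)C(C)(C)C)COS(=O)(=O)C(F)(F)F | intermediate
7 | (2S,3S)-2-(tert-butyldimethylsilyloxy)-3,7-dimethyl-3-(trimethylsilyloxy)oct-6-en-1-yl trifluoromethanesulfonate | CC(C)=CCC[C@](C)(O[Si](C)(C)C)[C@@H](O[Si](C)(C)C(C)(C)C)COS(=O)(=O)C(F)(F)F | intermediate
8 | 2-chloro-4-hydroxyphenylacetic acid | OC(=O)Cc1ccc(O)cc1Cl | starting material
9 | methyl 2-(2-chloro-4-hydroxyphenyl)acetate | COC(=O)Cc1ccc(O)cc1Cl | intermediate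
10 | methyl 2-(2-chloro-4-hydroxy-5-iodophenyl)acetate | COC(=O)Cc1cc(I)c(O)cc1Cl | intermediate
11 | methyl 2-[2-chloro-5-iodo-4-(triisopropylsilyloxy)phenyl]acetate | COC(=O)Cc1cc(I)c(O[Si](C(C)C)(C(C)C)C(C)C)cc1Cl | intermediate
12 | methyl 2-[2-chloro-5-(3-methylbut-2-en-1-yl)-4-(triisopropylsilyloxy)phenyl]acetate | COC(=O)Cc1cc(CC=C(C)C)c(O[Si](C(C)C)(C(C)C)C(C)C)cc1Cl | intermediate
13 | lithium enolate of 12 | [Li+].COC([O-])=Cc1cc(CC=C(C)C)c(O[Si](C(C)C)(C(C)C)C(C)C)cc1Cl | intermediate
14 | methyl (4S,5S)-4-(tert-butyldimethylsilyloxy)-2-[2-chloro-5-(3-methylbut-2-en-1-yl)-4-(triisopropylsilyloxy)phenyl]-5,9-dimethyl-5-(trimethylsilyloxy)dec-8-enoate, both C2 epimers | CC(C)=CCC[C@](C)(O[Si](C)(C)C)[C@@H](O[Si](C)(C)C(C)(C)C)CC(C(=O)OC)c1cc(CC=C(C)C)c(O[Si](C(C)C)(C(C)C)C(C)C)cc1Cl | intermediate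
15 | methyl (4S,5S)-4-(tert-butyldimethylsilyloxy)-2-[2-chloro-5-(3-methylbut-2-en-1-yl)-4-(triisopropylsilyloxy)phenyl]-5-hydroxy-5,9-dimethyldec-8-enoate, both C2 epimers | CC(C)=CCC[C@](C)(O)[C@@H](O[Si](C)(C)C(C)(C)C)CC(C(=O)OC)c1cc(CC=C(C)C)c(O[Si](C(C)C)(C(C)C)C(C)C)cc1Cl | intermediate
16 | (5S,6S)-5-(tert-butyldimethylsilyloxy)-3-[2-chloro-5-(3-methylbut-2-en-1-yl)-4-(triisopropylsilyloxy)phenyl]-6-methyl-6-(4-methylpent-3-en-1-yl)tetrahydro-2H-pyran-2-one, both C3 epimers | CC(C)=CCC[C@]1(C)OC(=O)C(C[C@@H]1O[Si](C)(C)C(C)(C)C)c1cc(CC=C(C)C)c(O[Si](C(C)C)(C(C)C)C(C)C)cc1Cl | intermediate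
17 | potassium enolate of 16 | [K+].CC(C)=CCC[C@]1(C)OC([O-])=C(C[C@@H]1O[Si](C)(C)C(C)(C)C)c1cc(CC=C(C)C)c(O[Si](C(C)C)(C(C)C)C(C)C)cc1Cl | intermediate
18 | (2S,3S)-3-(tert-butyldimethylsilyloxy)-5-[2-chloro-5-(3-methylbut-2-en-1-yl)-4-(triisopropylsilyloxy)phenyl]-2-methyl-2-(4-methylpent-3-en-1-yl)-3,4-dihydro-2H-pyran-6-yl diphenyl phosphate | CC(C)=CCC[C@]1(C)OC(OP(=O)(Oc2ccccc2)Oc2ccccc2)=C(C[C@@H]1O[Si](C)(C)C(C)(C)C)c1cc(CC=C(C)C)c(O[Si](C(C)C)(C(C)C)C(C)C)cc1Cl | intermediate
19 | 4-bromoresorcinol (4-bromobenzene-1,3-diol) | Oc1ccc(Br)c(O)c1 | starting material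
20 | 1-bromo-2,4-bis(tert-butyldimethylsilyloxy)benzene | CC(C)(C)[Si](C)(C)Oc1ccc(Br)c(O[Si](C)(C)C(C)(C)C)c1 | intermediate
21 | 2-[2,4-bis(tert-butyldimethylsilyloxy)phenyl]-4,4,5,5-tetramethyl-1,3,2-dioxaborolane | CC(C)(C)[Si](C)(C)Oc1ccc(B2OC(C)(C)C(C)(C)O2)c(O[Si](C)(C)C(C)(C)C)c1 | intermediate
22 | (2S,3S)-6-[2,4-bis(tert-butyldimethylsilyloxy)phenyl]-3-(tert-butyldimethylsilyloxy)-5-[2-chloro-5-(3-methylbut-2-en-1-yl)-4-(triisopropylsilyloxy)phenyl]-2-methyl-2-(4-methylpent-3-en-1-yl)-3,4-dihydro-2H-pyran | CC(C)=CCC[C@]1(C)OC(c2ccc(O[Si](C)(C)C(C)(C)C)cc2O[Si](C)(C)C(C)(C)C)=C(C[C@@H]1O[Si](C)(C)C(C)(C)C)c1cc(CC=C(C)C)c(O[Si](C(C)C)(C(C)C)C(C)C)cc1Cl | intermediate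
23 | 4-[(2S,3S)-5-[2-chloro-4-hydroxy-5-(3-methylbut-2-en-1-yl)phenyl]-3-hydroxy-2-methyl-2-(4-methylpent-3-en-1-yl)-3,4-dihydro-2H-pyran-6-yl]benzene-1,3-diol | CC(C)=CCC[C@]1(C)OC(c2ccc(O)cc2O)=C(C[C@@H]1O)c1cc(CC=C(C)C)c(O)cc1Cl | intermediate
24 | CNP0185870.1, the (2S,3S)-configured dihydropyrano-fused dibenzo[b,f]oxepine | CC(C)=CCC[C@]1(C)OC2=C(C[C@@H]1O)c1cc(CC=C(C)C)c(O)cc1Oc1cc(O)ccc12 | target

## Step count and least certain steps

Total step count: 17 steps. Longest linear sequence: 11 steps (steps 1–5, 10–12 and 15–17, from nerol 1).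

Step 17 (key step). The most likely failure is slow oxidative addition into an aryl chloride made very electron-rich by the ring A phenoxide. Intermolecular O-arylation through the unhindered phenoxides and binding of the catalyst by the polyphenoxide could then overtake ring closure. The fallback closes the ring on a partly protected substrate and deprotects afterwards. It sets out from 22. K2CO3 in MeOH at 0 °C should cleave the two aryl tert-butyldimethylsilyl ethers of ring C much faster than the aryl triisopropylsilyl ether of ring A or the hindered alkyl silyl ether. This gives 4-[(2S,3S)-3-(tert-butyldimethylsilyloxy)-5-[2-chloro-5-(3-methylbut-2-en-1-yl)-4-(triisopropylsilyloxy)phenyl]-2-methyl-2-(4-methylpent-3-en-1-yl)-3,4-dihydro-2H-pyran-6-yl]benzene-1,3-diol F1. Under the catalyst system of step 17, F1 offers an aryl chloride without a phenoxide on its ring, no free alcohol and good solubility in toluene. It should close to the oxepine still silylated on the ring A oxygen and the ring D oxygen, F2. Bu4NF in THF then removes both silyl groups, and the sequence comes back to the route at 24.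

Step 15. The tetrasubstituted alkenylpalladium intermediate is congested, so transmetalation may be slow; protodeboronation of the electron-rich ortho-silyloxy boronate and hydrolysis of the ketene acetal phosphate under aqueous base could then win. The fallback is a Negishi coupling, which changes the coupling manifold from boron under aqueous base to zinc under anhydrous, base-free conditions. It sets out from 20. Insertion of Mg in the presence of LiCl and ZnCl2 in THF gives [2,4-bis(tert-butyldimethylsilyloxy)phenyl]zinc chloride F3. F3 is coupled with phosphate 18 using Pd(PPh3)4 in THF at 60 °C, and the sequence comes back to the route at 22.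

Step 10. SN2 displacement at the β-branched, β-silyloxy primary carbon may be slow, so that decomposition of the triflate or proton transfer consumes the partners. The fallback uses a far more nucleophilic dianion in place of the ester enolate. It sets out from 12. Me3SnOH in 1,2-dichloroethane at 80 °C hydrolyses the methyl ester without touching the aryl silyl ether and gives 2-[2-chloro-5-(3-methylbut-2-en-1-yl)-4-(triisopropylsilyloxy)phenyl]acetic acid F4. LiN(i-Pr)2 (2.2 equiv) in THF converts F4 into its dilithium enediolate F5, which is alkylated with triflate 7 at −78 °C to give (4S,5S)-4-(tert-butyldimethylsilyloxy)-2-[2-chloro-5-(3-methylbut-2-en-1-yl)-4-(triisopropylsilyloxy)phenyl]-5,9-dimethyl-5-(trimethylsilyloxy)dec-8-enoic acid F6. Esterification of F6 with Me3SiCHN2 in MeOH–toluene brings the sequence back to the route at 14.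

Step 11. Acid-catalysed transesterification at the tertiary hydroxyl may be slow. Prolonged acid exposure could then remove the secondary silyl ether, which opens the way to the five-membered lactone, or add the hydroxyl across the side-chain olefin. The fallback replaces transesterification by a reduction–oxidation relay. It sets out from 14. i-Bu2AlH (2.5 equiv) in CH2Cl2 reduces the ester to (4S,5S)-4-(tert-butyldimethylsilyloxy)-2-[2-chloro-5-(3-methylbut-2-en-1-yl)-4-(triisopropylsilyloxy)phenyl]-5,9-dimethyl-5-(trimethylsilyloxy)dec-8-en-1-ol F7. PPTS in MeOH frees the tertiary hydroxyl and gives the 1,5-diol F8. TEMPO (cat.) with PhI(OAc)2 in CH2Cl2 oxidises the primary alcohol, the resulting hydroxy aldehyde closes spontaneously to the lactol F9, and F9 is oxidised further in the same flask. The sequence comes back to the route at 16.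

Step 2. The opening may acquire carbocation character at C3, with partial loss of stereochemical integrity, or water may attack C2. The fallback delivers a carboxylate within a titanium chelate instead of using free aqueous acid. It sets out from 2. Ti(OiPr)4 and benzoic acid in CH2Cl2 should open the titanium-bound epoxy alcohol at C3 with inversion to give (2S,3S)-1,2-dihydroxy-3,7-dimethyloct-6-en-3-yl benzoate F10, possibly together with acyl-migrated isomers. K2CO3 in MeOH removes the benzoate, and the sequence comes back to the route at 3.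

Step 9. The prenyl group may be transferred through its tertiary carbon (allylic transposition), giving the branched isomer. The fallback installs an allyl group, for which this question does not arise, and builds the prenyl terminus by metathesis. It sets out from 11. Stille coupling with allyltributylstannane and Pd(PPh3)4 in DMF gives methyl 2-[2-chloro-5-(prop-2-en-1-yl)-4-(triisopropylsilyloxy)phenyl]acetate F11. Cross-metathesis of F11 with excess 2-methylbut-2-ene and the second-generation Grubbs catalyst RuCl2(=CHPh)(PCy3)(H2IMes) in CH2Cl2 at 40 °C brings the sequence back to the route at 12.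

## Further compounds

F1 | step 17 | 4-[(2S,3S)-3-(tert-butyldimethylsilyloxy)-5-[2-chloro-5-(3-methylbut-2-en-1-yl)-4-(triisopropylsilyloxy)phenyl]-2-methyl-2-(4-methylpent-3-en-1-yl)-3,4-dihydro-2H-pyran-6-yl]benzene-1,3-diol | CC(C)=CCC[C@]1(C)OC(c2ccc(O)cc2O)=C(C[C@@H]1O[Si](C)(C)C(C)(C)C)c1cc(CC=C(C)C)c(O[Si](C(C)C)(C(C)C)C(C)C)cc1Cl
F2 | step 17 | target carrying a triisopropylsilyl ether on the ring A oxygen and a tert-butyldimethylsilyl ether on the ring D oxygen | CC(C)=CCC[C@]1(C)OC2=C(C[C@@H]1O[Si](C)(C)C(C)(C)C)c1cc(CC=C(C)C)c(O[Si](C(C)C)(C(C)C)C(C)C)cc1Oc1cc(O)ccc12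
F3 | step 15 | [2,4-bis(tert-butyldimethylsilyloxy)phenyl]zinc chloride | CC(C)(C)[Si](C)(C)Oc1ccc([Zn]Cl)c(O[Si](C)(C)C(C)(C)C)c1
F4 | step 10 | 2-[2-chloro-5-(3-methylbut-2-en-1-yl)-4-(triisopropylsilyloxy)phenyl]acetic acid | OC(=O)Cc1cc(CC=C(C)C)c(O[Si](C(C)C)(C(C)C)C(C)C)cc1Cl
F5 | step 10 | dilithium enediolate of F4 | [Li+].[Li+].[O-]C([O-])=Cc1cc(CC=C(C)C)c(O[Si](C(C)C)(C(C)C)C(C)C)cc1Cl
F6 | step 10 | (4S,5S)-4-(tert-butyldimethylsilyloxy)-2-[2-chloro-5-(3-methylbut-2-en-1-yl)-4-(triisopropylsilyloxy)phenyl]-5,9-dimethyl-5-(trimethylsilyloxy)dec-8-enoic acid, both C2 epimers | CC(C)=CCC[C@](C)(O[Si](C)(C)C)[C@@H](O[Si](C)(C)C(C)(C)C)CC(C(=O)O)c1cc(CC=C(C)C)c(O[Si](C(C)C)(C(C)C)C(C)C)cc1Cl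
F7 | step 11 | (4S,5S)-4-(tert-butyldimethylsilyloxy)-2-[2-chloro-5-(3-methylbut-2-en-1-yl)-4-(triisopropylsilyloxy)phenyl]-5,9-dimethyl-5-(trimethylsilyloxy)dec-8-en-1-ol, both C2 epimers | CC(C)=CCC[C@](C)(O[Si](C)(C)C)[C@@H](O[Si](C)(C)C(C)(C)C)CC(CO)c1cc(CC=C(C)C)c(O[Si](C(C)C)(C(C)C)C(C)C)cc1Cl
F8 | step 11 | (4S,5S)-4-(tert-butyldimethylsilyloxy)-2-[2-chloro-5-(3-methylbut-2-en-1-yl)-4-(triisopropylsilyloxy)phenyl]-5,9-dimethyldec-8-ene-1,5-diol, both C2 epimers | CC(C)=CCC[C@](C)(O)[C@@H](O[Si](C)(C)C(C)(C)C)CC(CO)c1cc(CC=C(C)C)c(O[Si](C(C)C)(C(C)C)C(C)C)cc1Cl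
F9 | step 11 | (5S,6S)-5-(tert-butyldimethylsilyloxy)-3-[2-chloro-5-(3-methylbut-2-en-1-yl)-4-(triisopropylsilyloxy)phenyl]-6-methyl-6-(4-methylpent-3-en-1-yl)tetrahydro-2H-pyran-2-ol, mixture of C2 and C3 epimers | CC(C)=CCC[C@]1(C)OC(O)C(C[C@@H]1O[Si](C)(C)C(C)(C)C)c1cc(CC=C(C)C)c(O[Si](C(C)C)(C(C)C)C(C)C)cc1Cl
F10 | step 2 | (2S,3S)-1,2-dihydroxy-3,7-dimethyloct-6-en-3-yl benzoate | CC(C)=CCC[C@](C)(OC(=O)c1ccccc1)[C@@H](O)CO
F11 | step 9 | methyl 2-[2-chloro-5-(prop-2-en-1-yl)-4-(triisopropylsilyloxy)phenyl]acetate | COC(=O)Cc1cc(CC=C)c(O[Si](C(C)C)(C(C)C)C(C)C)cc1Cl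
A1 | alternative 1 | methyl 2-[4-hydroxy-5-(3-methylbut-2-en-1-yl)-2-(3-triisopropylsilyloxyphenoxy)phenyl]acetate | COC(=O)Cc1cc(CC=C(C)C)c(O)cc1Oc1cccc(O[Si](C(C)C)(C(C)C)C(C)C)c1
A2 | alternative 1 | methyl (5E)-3-diazo-9-methyl-4-oxodeca-5,8-dienoate | COC(=O)CC(=[N+]=[N-])C(=O)/C=C/CC=C(C)C
A3 | alternative 1 | 1-(ethynyloxy)-3-(triisopropylsilyloxy)benzene | C#COc1cccc(O[Si](C(C)C)(C(C)C)C(C)C)c1
A4 | alternative 2 | tetracyclic oxepine with a pinacol boronate on the ring C carbon para to C10, a trimethylsilyl group on the ring C carbon ortho to C10 and tert-butyldimethylsilyl ethers on the ring A and ring D oxygens | CC(C)=CCC[C@]1(C)OC2=C(C[C@@H]1O[Si](C)(C)C(C)(C)C)c1cc(CC=C(C)C)c(O[Si](C)(C)C(C)(C)C)cc1Oc1cc(B3OC(C)(C)C(C)(C)O3)cc([Si](C)(C)C)c12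
A5 | alternative 2 | (2S,3S)-3-(tert-butyldimethylsilyloxy)-5-[4-(tert-butyldimethylsilyloxy)-2-(ethynyloxy)-5-(3-methylbut-2-en-1-yl)phenyl]-2-methyl-2-(4-methylpent-3-en-1-yl)-6-[(trimethylsilyl)ethynyl]-3,4-dihydro-2H-pyran | CC(C)=CCC[C@]1(C)OC(C#C[Si](C)(C)C)=C(C[C@@H]1O[Si](C)(C)C(C)(C)C)c1cc(CC=C(C)C)c(O[Si](C)(C)C(C)(C)C)cc1OC#C
A6 | alternative 2 | 2-ethynyl-4,4,5,5-tetramethyl-1,3,2-dioxaborolane | C#CB1OC(C)(C)C(C)(C)O1
A7 | alternative 3 | 11-[(2S,3S)-2-(tert-butyldimethylsilyloxy)-3,7-dimethyl-3-(triethylsilyloxy)oct-6-en-1-yl]-3,7-bis(tert-butyldimethylsilyloxy)dibenzo[b,f]oxepin-10(11H)-one, both C11 epimers | CC(C)=CCC[C@](C)(O[Si](CC)(CC)CC)[C@@H](O[Si](C)(C)C(C)(C)C)CC1C(=O)c2ccc(O[Si](C)(C)C(C)(C)C)cc2Oc2cc(O[Si](C)(C)C(C)(C)C)ccc12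
A8 | alternative 3 | 9-[(3S,4S)-1,1-dibromo-3-(tert-butyldimethylsilyloxy)-4,8-dimethyl-4-(triethylsilyloxy)non-7-en-1-yl]-3,6-bis(tert-butyldimethylsilyloxy)-9H-xanthen-9-ol | CC(C)=CCC[C@](C)(O[Si](CC)(CC)CC)[C@@H](O[Si](C)(C)C(C)(C)C)CC(Br)(Br)C1(O)c2ccc(O[Si](C)(C)C(C)(C)C)cc2Oc2cc(O[Si](C)(C)C(C)(C)C)ccc12
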